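**Plan**

1. Retrosynthesis: the 4,5-cis-epoxide is traced to a 4,5-syn-diol of a 4E-alkene (C4–O kept, C5 inverted on closure) and the 1,10-epoxide to the 1(10)E-alkene. Adding a C2=C3 bond and rejoining C5–C10 (reverse of a 6π ring opening) leads to a trans-fused eudesma-1,3-diene that already carries the butenolide and both esters.
2. In the decalin the lactone is cut at C7=C11 (Horner–Wadsworth–Emmons) and O6–C12. The C6–O and C8–O bonds come from enolate oxidations of a C7 ketone, the diene from an enol triflate of a 1-en-3-one, and ring A (C1–C10, C4–C5) from a Robinson annulation of dihydrocarvone with pent-1-en-3-one.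
3. Forward: ring A is annulated onto the carvone ring (ring B), the isopropenyl group is degraded to the C7 ketone, and the γ-lactone is closed. Light then cuts the C5–C10 bond so that the two six-membered rings become the ten-membered ring, and the epoxides come last.
4. Stereochemistry: C5 of (S)-carvone sets the C10 methyl and is then erased; Li/NH3 gives the trans ring fusion; the axial C10 methyl sends both enolate oxidations to the α face (6α-O, 8α-O); the trans fusion dictates the E,Z,E triene.
5. Outer-face attack on the crown conformer of the germacradienolide sets C1, C10 and C4, and SN2 closure inverts C5. The cis-epoxide oxygen lies anti to the C6–O bond, a face that a 4Z-alkene would turn into the ring, hence the 4E-alkene. The glycidate centre is bought.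

Key step: step 20

Remark: eudesmane numbering is used for the decalins and germacrane numbering for the ten-membered rings (C14 on C10, C15 on C4, C11–C13 the lactone carbons; ring A = C1–C5 and C10, ring B = C5–C10; β = face of the C10 methyl); compounds 18, 19 and 26 are taken as purchasable.

**Route**

Step 1
Reactants: 1 (S)-(+)-carvone
Product: 2 (2S,5S)-dihydrocarvone (formed together with its C2 epimer and used as such)
Conditions: Zn dust, KOH, EtOH/H2O, reflux
Reagents that add atoms: none
Why: Conjugate reduction of the enone by zinc in alkali leaves the ketone and the isolated isopropenyl group untouched; the configuration at C2 is irrelevant because C2 becomes the enolate carbon in step 2.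

Step 2
Reactants: 2 (2S,5S)-dihydrocarvone; 3 pent-1-en-3-one
Product: 5 (4aS,7S)-1,4a-dimethyl-7-(prop-1-en-2-yl)-4,4a,5,6,7,8-hexahydronaphthalen-2(3H)-one (7α-isopropenyl-10β-methyl-eudesma-4,11-dien-3-one), via ketol 4 (not isolated)
Conditions: KOH (cat.), EtOH/Et2O, −10 → 20 °C; then KOH, EtOH, reflux
Reagents that add atoms: none
Why: Robinson annulation (Michael addition of the more substituted enolate of 2 to 3, aldol closure to ketol 4, dehydration) builds ring A, and the enone is expected to add to the enolate face that places the new C10 methyl trans to the isopropenyl group (axial attack on the chair-like enolate with equatorial isopropenyl), so C5 of carvone sets the quaternary centre.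

Step 3
Reactants: 5 7α-isopropenyl-10β-methyl-eudesma-4,11-dien-3-one
Product: 6 (4S,5S,7S,10S)-7-isopropenyl-4,10-dimethyldecalin-3-one (trans-fused: 5α-H and 10β-CH3; 4α-CH3; 7α-isopropenyl)
Conditions: Li, NH3(l)/THF, t-BuOH (1 equiv), −78 °C; NH4Cl
Reagents that add atoms: none
Why: Dissolving-metal (Birch-type) reduction of the 4-en-3-one protonates C5 axially, anti to the C10 methyl, which should give the trans ring fusion (5α-H); the C4 methyl settles equatorial on work-up and stops being a stereocentre in step 6.

Step 4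
Reactants: 6 trans-fused 7α-isopropenyl-4α,10β-dimethyldecalin-3-one
Product: 8 7α-isopropenyl-4α,10β-dimethyl-5α-decal-1-en-3-one, via silyl enol ether 7 (not isolated)
Conditions: LiN(i-Pr)2, Me3SiCl, THF, −78 °C; then Pd(OAc)2 (1 equiv), MeCN, 20 °C
Reagents that add atoms: none
Why: Saegusa–Ito oxidation: kinetic deprotonation takes the C2 methylene and not the C4 methine, and Pd(OAc)2 dehydrogenates silyl enol ether 7 to the 1-en-3-one without touching the isopropenyl group.

Step 5
Reactants: 8 7α-isopropenyl-4α,10β-dimethyl-5α-decal-1-en-3-one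
Product: 10 7α-acetoxy-4α,10β-dimethyl-5α-decal-1-en-3-one (11,12,13-trinor-eudesmane), via methoxy hydroperoxide 9 (not isolated)
Conditions: O3, CH2Cl2/MeOH, −78 °C (stopped when the isopropenyl group is consumed); then Ac2O, Et3N, DMAP (cat.), CH2Cl2, 0 → 40 °C
Reagents that add atoms: ozone, [O-][O+]=O
Why: Ozone attacks the electron-rich 1,1-disubstituted alkene much faster than the enone, and Criegee rearrangement of the acetylated methoxy hydroperoxide 9 shifts C7 from carbon to oxygen with retention, which turns the side chain into the 7α-acetate.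

Step 6
Reactants: 10 7α-acetoxy-4α,10β-dimethyl-5α-decal-1-en-3-one
Product: 11 7α-acetoxy-11,12,13-trinor-5α-eudesma-1,3-dien-3-yl trifluoromethanesulfonate
Conditions: Tf2O, 2,6-di-tert-butyl-4-methylpyridine, CH2Cl2, 0 → 20 °C
Reagents that add atoms: trifluoromethanesulfonic anhydride, O=S(=O)(OS(=O)(=O)C(F)(F)F)C(F)(F)F
Why: Enol triflate formation from an enone with Tf2O and a hindered pyridine: O-sulfonylation and loss of H-4, the only proton available since C10 is quaternary, should give the cross-conjugated dienyl triflate under conditions that spare the acetate.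

Step 7
Reactants: 11 dienyl triflate
Product: 12 7α-acetoxy-11,12,13-trinor-5α-eudesma-1,3-diene
Conditions: Pd(OAc)2 (cat.), PPh3, HCO2H, n-Bu3N, DMF, 60 °C
Reagents that add atoms: none
Why: Palladium-catalysed hydride transfer from formate (oxidative addition of the C–OTf bond to zerovalent palladium, decarboxylation of the formate complex, reductive elimination) replaces the triflate by hydrogen and leaves the homoannular diene of ring A.

Step 8
Reactants: 12 7α-acetoxy-11,12,13-trinor-5α-eudesma-1,3-diene
Product: 13 11,12,13-trinor-5α-eudesma-1,3-dien-7α-ol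
Conditions: K2CO3, MeOH, 20 °C
Reagents that add atoms: none
Why: Base-catalysed transesterification with methanol frees the C7 alcohol and does not affect the diene.

Step 9
Reactants: 13 11,12,13-trinor-5α-eudesma-1,3-dien-7α-ol
Product: 14 11,12,13-trinor-5α-eudesma-1,3-dien-7-one (trans-fused, 10β-CH3)
Conditions: Dess–Martin periodinane, NaHCO3, CH2Cl2, 0 → 20 °C
Reagents that add atoms: none
Why: Dess–Martin oxidation under buffered, non-acidic conditions converts the axial secondary alcohol into the C7 ketone and is compatible with the acid- and peracid-sensitive diene.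

Step 10
Reactants: 14 11,12,13-trinor-5α-eudesma-1,3-dien-7-one
Product: 15 8α-hydroxy-11,12,13-trinor-5α-eudesma-1,3-dien-7-one
Conditions: KN(SiMe3)2, THF, −78 °C; 2-(phenylsulfonyl)-3-phenyloxaziridine, −78 °C; AcOH
Reagents that add atoms: 2-(phenylsulfonyl)-3-phenyloxaziridine, O=S(=O)(N1OC1c1ccccc1)c1ccccc1
Why: Davis oxidation of the potassium enolate: by analogy with trans-fused 3-keto steroids the ketone should enolise towards C8 and not towards C6, and the oxaziridine (chosen over a peracid because of the diene) approaches anti to the axial C10 methyl, which sets the equatorial 8α-hydroxyl.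

Step 11
Reactants: 15 8α-hydroxy-11,12,13-trinor-5α-eudesma-1,3-dien-7-one
Product: 16 8α-(tert-butyldimethylsilyloxy)-11,12,13-trinor-5α-eudesma-1,3-dien-7-one
Conditions: t-BuMe2SiCl, imidazole, DMF, 20 °C
Reagents that add atoms: tert-butyldimethylsilyl chloride, CC(C)(C)[Si](C)(C)Cl
Why: Standard silylation of the secondary alcohol; the silyl ether also blocks enolisation towards C8 in step 12.

Step 12
Reactants: 16 8α-(tert-butyldimethylsilyloxy)-11,12,13-trinor-5α-eudesma-1,3-dien-7-one
Product: 17 8α-(tert-butyldimethylsilyloxy)-6α-hydroxy-11,12,13-trinor-5α-eudesma-1,3-dien-7-one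
Conditions: KN(SiMe3)2, THF, −78 °C; 2-(phenylsulfonyl)-3-phenyloxaziridine, −78 °C; AcOH
Reagents that add atoms: 2-(phenylsulfonyl)-3-phenyloxaziridine, O=S(=O)(N1OC1c1ccccc1)c1ccccc1
Why: Second Davis oxidation: with C8 carrying the silyloxy group, deprotonation should occur at C6, and attack anti to the axial C10 methyl gives the equatorial 6α-hydroxyl, cis to O-8 and free for lactone formation.

Step 13
Reactants: 18 benzyl 2-(diethoxyphosphoryl)acetate; 19 (triisopropylsiloxy)methyl chloride
Product: 20 benzyl 2-(diethoxyphosphoryl)-3-(triisopropylsilyloxy)propanoate (racemic)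
Conditions: NaH, THF, 0 °C; then 19, 0 → 20 °C
Reagents that add atoms: none
Why: C-Alkylation of the sodium phosphonoacetate with the reactive α-chloro ether 19 introduces the future C13 as a silyl-protected hydroxymethyl group, whose silyloxide is too poor a leaving group for β-elimination to compete later.

Step 14
Reactants: 20 benzyl 2-(diethoxyphosphoryl)-3-(triisopropylsilyloxy)propanoate
Product: 21 2-(diethoxyphosphoryl)-3-(triisopropylsilyloxy)propanoic acid
Conditions: H2 (1 atm), Pd/C, EtOAc, 20 °C
Reagents that add atoms: none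
Why: Hydrogenolysis of the benzyl ester liberates the acid under neutral conditions that leave the phosphonate and the silyl ether intact.

Step 15
Reactants: 17 8α-(tert-butyldimethylsilyloxy)-6α-hydroxy-11,12,13-trinor-5α-eudesma-1,3-dien-7-one; 21 2-(diethoxyphosphoryl)-3-(triisopropylsilyloxy)propanoic acid
Product: 22 6α-O-[2-(diethoxyphosphoryl)-3-(triisopropylsilyloxy)propanoyl] ester of 17 (epimers at the phosphonate carbon)
Conditions: DCC, DMAP (cat.), CH2Cl2, 0 → 20 °C
Reagents that add atoms: none
Why: Steglich esterification (carbodiimide, DMAP) acylates the only free hydroxyl, O-6, so the later lactone oxygen is fixed at C6.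

Step 16
Reactants: 22 phosphonoacyl ester
Product: 23 8α-(tert-butyldimethylsilyloxy)-13-(triisopropylsilyloxy)-5α-eudesma-1,3,7(11)-trien-12,6α-olide
Conditions: NaH, THF, 0 → 20 °C
Reagents that add atoms: none
Why: Intramolecular Horner–Wadsworth–Emmons olefination: the phosphonate carbanion adds to the electron-poor C7 ketone five atoms away and eliminates phosphate, closing the butenolide with the C7=C11 double bond and C13 in place.

Step 17
Reactants: 23 bis-silyl butenolide
Product: 24 8α,13-dihydroxy-5α-eudesma-1,3,7(11)-trien-12,6α-olide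
Conditions: HF·pyridine, pyridine, THF, 0 → 20 °C
Reagents that add atoms: none
Why: Fluoride cleavage of both silyl ethers (Si–F bond formation) with pyridine-buffered HF, conditions the diene and the butenolide should tolerate.

Step 18
Reactants: 24 8α,13-dihydroxy-5α-eudesma-1,3,7(11)-trien-12,6α-olide
Product: 25 13-acetoxy-8α-hydroxy-5α-eudesma-1,3,7(11)-trien-12,6α-olide
Conditions: AcCl, 2,4,6-collidine, CH2Cl2, −78 °C
Reagents that add atoms: acetyl chloride, CC(Cl)=O
Why: Acylation with acetyl chloride and a hindered pyridine at low temperature is selective for the primary allylic hydroxyl over the hindered secondary 8α-hydroxyl.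

Step 19
Reactants: 25 13-acetoxy-8α-hydroxy-5α-eudesma-1,3,7(11)-trien-12,6α-olide; 26 methyl (S)-2-methyloxirane-2-carboxylate
Product: 29 (5S,6R,8S,10S)-13-acetoxy-8-[(2S)-2-methyloxirane-2-carbonyloxy]eudesma-1,3,7(11)-trien-12,6-olide (trans-fused), via potassium carboxylate 27 (not isolated), via mixed anhydride 28 (not isolated)
Conditions: 26, KOSiMe3, THF, 20 °C; 2,4,6-trichlorobenzoyl chloride, 0 °C; then 25, DMAP, toluene, 20 °C
Reagents that add atoms: none
Why: Yamaguchi esterification: silanolate cleavage of the methyl ester gives carboxylate 27, which is activated as mixed anhydride 28 and transferred by DMAP to the hindered 8α-hydroxyl; the acid has no α-hydrogen, so its stereocentre cannot epimerise.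

Step 20
Reactants: 29 trans-fused eudesma-1,3,7(11)-trien-12,6α-olide diester
Product: 31 (1(10)E,4E)-13-acetoxy-8α-[(2S)-2-methyloxirane-2-carbonyloxy]germacra-1(10),4,7(11)-trien-12,6α-olide, via tetraene 30 (not isolated)
Conditions: hν (254 nm, quartz), THF/MeOH, −78 °C, Ar, to partial conversion; then KO2CN=NCO2K, AcOH, −78 → −30 °C
Reagents that add atoms: none
Why: Irradiation excites the ring A cyclohexa-1,3-diene (C1=C2–C3=C4), which undergoes the photochemically allowed conrotatory 6π electrocyclic ring opening; the C5–C10 σ bond common to both six-membered rings is cut, so the ten-membered ring of tetraene 30 arises by fragmentation of the decalin and no ring is closed. The closest known reactions are the opening of provitamin D to previtamin D and of trans-fused eudesma-1,3-dienes to (E,Z,E)-cyclodeca-1,3,5-trienes followed by reduction of the central alkene. No stereocentre is created; the alkene geometries follow from the trans ring fusion, in which the C10 methyl and H-5 are pseudo-axial on ring A on opposite faces, so the conrotation that continues the fixed helicity of the diene turns both inward and C9 and C6 outward: C1=C10 and C4=C5 become E and C2=C3 stays Z. The selectivity needed is this torquoselectivity (E,Z,E and not Z,Z,Z) together with excitation of the diene (absorbing near 265 nm) and not of the weakly absorbing butenolide; the rigid trans-decalin secures the first, the wavelength and partial conversion the second. Because the triene recloses thermally (disrotatory) and undergoes 1,7-hydrogen shifts on warming, diimide generated below −30 °C is added to the cold photolysate; it transfers H2 suprafacially to the least substituted central Z-alkene C2=C3 and leaves the trisubstituted and the conjugated tetrasubstituted alkenes.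

Step 21
Reactants: 31 (1(10)E,4E)-germacra-1(10),4,7(11)-trien-12,6α-olide diester
Product: 32 (1R,10R)-13-acetoxy-1,10-epoxy-8α-[(2S)-2-methyloxirane-2-carbonyloxy]germacra-4E,7(11)-dien-12,6α-olide
Conditions: dimethyldioxirane (1 equiv), acetone/CH2Cl2, −78 → −30 °C
Reagents that add atoms: dimethyldioxirane, CC1(C)OO1
Why: Electrophilic epoxidation with a neutral dioxirane: C1=C10 is the most electron-rich alkene (C4=C5 is deactivated by the allylic lactone oxygen, C7=C11 is conjugated), and in the crown conformer of the (E,E)-germacradienolide, with C14 and C15 both on the β face, only the outer face of the alkene is open, which should give the (1R,10R)-epoxide (1β,10α).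

Step 22
Reactants: 32 1,10-epoxy-germacra-4E,7(11)-dien-12,6α-olide diester
Product: 33 (1R,4R,5R,6S,8S,10R)-13-acetoxy-1,10-epoxy-4,5-dihydroxy-8-[(2S)-2-methyloxirane-2-carbonyloxy]germacr-7(11)-en-12,6-olide
Conditions: OsO4 (cat.), N-methylmorpholine N-oxide, acetone/H2O, 0 → 20 °C; Na2SO3
Reagents that add atoms: 4-methylmorpholine N-oxide, C[N+]1([O-])CCOCC1; water, O; osmium tetroxide as the oxygen carrier, O=[Os](=O)(=O)=O
Why: Catalytic osmylation with an amine N-oxide (syn-dihydroxylation): the remaining trisubstituted alkene is attacked from its outer face, the face of the C6–O bond in the conformer in which H-6 eclipses the alkene, which sets C4 as in the target (4R) and C5 with the opposite configuration (5R); the conjugated C7=C11 bond is too electron-poor to react.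

Step 23
Reactants: 33 1,10-epoxy-4,5-diol
Product: 35 (1R,4R,5S,6S,8S,10R)-13-acetoxy-1,10:4,5-diepoxy-8-[(2S)-2-methyloxirane-2-carbonyloxy]germacr-7(11)-en-12,6-olide (target), via mesylate 34 (not isolated)
Conditions: MsCl, Et3N, CH2Cl2, −20 °C; then DBU, MeCN, 0 → 20 °C
Reagents that add atoms: none
Why: The secondary 5-hydroxyl is mesylated selectively (the tertiary 4-hydroxyl is inert), and the C4 alkoxide then displaces the mesylate in an intramolecular SN2 reaction (3-exo-tet) with inversion at C5, which closes the cis-epoxide (4R,5S) on the face that no direct epoxidation of a 4,5-alkene would reach.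

**Compound list**

1 | (S)-(+)-carvone, (5S)-2-methyl-5-(prop-1-en-2-yl)cyclohex-2-en-1-one | CC1=CC[C@@H](CC1=O)C(C)=C | starting material
2 | (2S,5S)-dihydrocarvone, trans-2-methyl-5-(prop-1-en-2-yl)cyclohexan-1-one (C2 epimer present) | C[C@H]1CC[C@@H](CC1=O)C(C)=C | intermediate
3 | pent-1-en-3-one | CCC(=O)C=C | starting material
4 | 5β-hydroxy-7α-isopropenyl-4α,10β-dimethyldecalin-3-one (aldol ketol) | C[C@H]1[C@@]2(O)C[C@@H](C(C)=C)CC[C@@]2(C)CCC1=O | intermediate
5 | (4aS,7S)-1,4a-dimethyl-7-(prop-1-en-2-yl)-4,4a,5,6,7,8-hexahydronaphthalen-2(3H)-one | CC1=C2C[C@@H](C(C)=C)CC[C@@]2(C)CCC1=O | intermediate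
6 | (4S,5S,7S,10S)-7-isopropenyl-4,10-dimethyldecalin-3-one (trans-fused, 5α-H, 10β-CH3, 4α-CH3, 7α-isopropenyl) | C[C@H]1[C@@H]2C[C@@H](C(C)=C)CC[C@@]2(C)CCC1=O | intermediate
7 | 7α-isopropenyl-4α,10β-dimethyl-3-(trimethylsilyloxy)-5α-decal-2-ene | C[C@H]1[C@@H]2C[C@@H](C(C)=C)CC[C@@]2(C)CC=C1O[Si](C)(C)C | intermediate
8 | 7α-isopropenyl-4α,10β-dimethyl-5α-decal-1-en-3-one | C[C@H]1[C@@H]2C[C@@H](C(C)=C)CC[C@@]2(C)C=CC1=O | intermediate
9 | 7α-(1-hydroperoxy-1-methoxyethyl)-4α,10β-dimethyl-5α-decal-1-en-3-one (epimers at the side-chain carbon) | C[C@H]1[C@@H]2C[C@@H](C(C)(OC)OO)CC[C@@]2(C)C=CC1=O | intermediate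
10 | 7α-acetoxy-4α,10β-dimethyl-5α-decal-1-en-3-one | C[C@H]1[C@@H]2C[C@@H](OC(C)=O)CC[C@@]2(C)C=CC1=O | intermediate
11 | 7α-acetoxy-11,12,13-trinor-5α-eudesma-1,3-dien-3-yl trifluoromethanesulfonate | CC=1[C@@H]2C[C@@H](OC(C)=O)CC[C@@]2(C)C=CC=1OS(=O)(=O)C(F)(F)F | intermediate
12 | 7α-acetoxy-11,12,13-trinor-5α-eudesma-1,3-diene | CC=1[C@@H]2C[C@@H](OC(C)=O)CC[C@@]2(C)C=CC=1 | intermediate
13 | 11,12,13-trinor-5α-eudesma-1,3-dien-7α-ol | CC=1[C@@H]2C[C@@H](O)CC[C@@]2(C)C=CC=1 | intermediate
14 | 11,12,13-trinor-5α-eudesma-1,3-dien-7-one | CC=1[C@@H]2CC(=O)CC[C@@]2(C)C=CC=1 | intermediate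
15 | 8α-hydroxy-11,12,13-trinor-5α-eudesma-1,3-dien-7-one | CC=1[C@@H]2CC(=O)[C@@H](O)C[C@@]2(C)C=CC=1 | intermediate
16 | 8α-(tert-butyldimethylsilyloxy)-11,12,13-trinor-5α-eudesma-1,3-dien-7-one | CC=1[C@@H]2CC(=O)[C@@H](O[Si](C)(C)C(C)(C)C)C[C@@]2(C)C=CC=1 | intermediate
17 | 8α-(tert-butyldimethylsilyloxy)-6α-hydroxy-11,12,13-trinor-5α-eudesma-1,3-dien-7-one | CC=1[C@@H]2[C@@H](O)C(=O)[C@@H](O[Si](C)(C)C(C)(C)C)C[C@@]2(C)C=CC=1 | intermediate
18 | benzyl 2-(diethoxyphosphoryl)acetate | CCOP(=O)(OCC)CC(=O)OCc1ccccc1 | starting material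
19 | (triisopropylsiloxy)methyl chloride | CC(C)[Si](OCCl)(C(C)C)C(C)C | starting material
20 | benzyl 2-(diethoxyphosphoryl)-3-(triisopropylsilyloxy)propanoate (racemic) | CCOP(=O)(OCC)C(CO[Si](C(C)C)(C(C)C)C(C)C)C(=O)OCc1ccccc1 | intermediate
21 | 2-(diethoxyphosphoryl)-3-(triisopropylsilyloxy)propanoic acid (racemic) | CCOP(=O)(OCC)C(CO[Si](C(C)C)(C(C)C)C(C)C)C(O)=O | intermediate
22 | 8α-(tert-butyldimethylsilyloxy)-6α-[2-(diethoxyphosphoryl)-3-(triisopropylsilyloxy)propanoyloxy]-11,12,13-trinor-5α-eudesma-1,3-dien-7-one | CC=1[C@@H]2[C@@H](OC(=O)C(CO[Si](C(C)C)(C(C)C)C(C)C)P(=O)(OCC)OCC)C(=O)[C@@H](O[Si](C)(C)C(C)(C)C)C[C@@]2(C)C=CC=1 | intermediate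
23 | 8α-(tert-butyldimethylsilyloxy)-13-(triisopropylsilyloxy)-5α-eudesma-1,3,7(11)-trien-12,6α-olide | CC(C)[Si](OCC1=C2[C@@H](O[Si](C)(C)C(C)(C)C)C[C@@]3(C)C=CC=C(C)[C@@H]3[C@H]2OC1=O)(C(C)C)C(C)C | intermediate
24 | 8α,13-dihydroxy-5α-eudesma-1,3,7(11)-trien-12,6α-olide | OCC1=C2[C@@H](O)C[C@@]3(C)C=CC=C(C)[C@@H]3[C@H]2OC1=O | intermediate
25 | 13-acetoxy-8α-hydroxy-5α-eudesma-1,3,7(11)-trien-12,6α-olide | CC(=O)OCC1=C2[C@@H](O)C[C@@]3(C)C=CC=C(C)[C@@H]3[C@H]2OC1=O | intermediate
26 | methyl (S)-2-methyloxirane-2-carboxylate | COC(=O)[C@]1(C)CO1 | starting material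
27 | potassium (S)-2-methyloxirane-2-carboxylate | [K+].[O-]C(=O)[C@]1(C)CO1 | intermediate
28 | (S)-2-methyloxirane-2-carboxylic 2,4,6-trichlorobenzoic anhydride | Clc1cc(Cl)c(C(=O)OC(=O)[C@]2(C)CO2)c(Cl)c1 | intermediate
29 | (5S,6R,8S,10S)-13-acetoxy-8-[(2S)-2-methyloxirane-2-carbonyloxy]eudesma-1,3,7(11)-trien-12,6-olide (trans-fused) | CC(=O)OCC1=C2[C@@H](OC(=O)[C@]3(C)CO3)C[C@@]3(C)C=CC=C(C)[C@@H]3[C@H]2OC1=O | intermediate
30 | (1(10)E,2Z,4E,6R,8S)-13-acetoxy-8-[(2S)-2-methyloxirane-2-carbonyloxy]germacra-1(10),2,4,7(11)-tetraen-12,6-olide | CC(=O)OCC1=C2[C@@H](OC(=O)[C@]3(C)CO3)C/C(C)=C/C=C\C(C)=C\[C@H]2OC1=O | intermediate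
31 | (1(10)E,4E,6R,8S)-13-acetoxy-8-[(2S)-2-methyloxirane-2-carbonyloxy]germacra-1(10),4,7(11)-trien-12,6-olide | CC(=O)OCC1=C2[C@@H](OC(=O)[C@]3(C)CO3)C/C(C)=C/CC/C(C)=C/[C@H]2OC1=O | intermediate
32 | (1R,4E,6R,8S,10R)-13-acetoxy-1,10-epoxy-8-[(2S)-2-methyloxirane-2-carbonyloxy]germacra-4,7(11)-dien-12,6-olide | CC(=O)OCC1=C2[C@@H](OC(=O)[C@]3(C)CO3)C[C@@]3(C)O[C@@H]3CC/C(C)=C/[C@H]2OC1=O | intermediate
33 | (1R,4R,5R,6S,8S,10R)-13-acetoxy-1,10-epoxy-4,5-dihydroxy-8-[(2S)-2-methyloxirane-2-carbonyloxy]germacr-7(11)-en-12,6-olide | CC(=O)OCC1=C2[C@@H](OC(=O)[C@]3(C)CO3)C[C@@]3(C)O[C@@H]3CC[C@@](C)(O)[C@H](O)[C@H]2OC1=O | intermediate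
34 | 5-O-methanesulfonate of 33 | CC(=O)OCC1=C2[C@@H](OC(=O)[C@]3(C)CO3)C[C@@]3(C)O[C@@H]3CC[C@@](C)(O)[C@H](OS(C)(=O)=O)[C@H]2OC1=O | intermediate
35 | (1R,4R,5S,6S,8S,10R)-13-acetoxy-1,10:4,5-diepoxy-8-[(2S)-2-methyloxirane-2-carbonyloxy]germacr-7(11)-en-12,6-olide | CC(=O)OCC1=C2[C@@H](OC(=O)[C@]3(C)CO3)C[C@@]3(C)O[C@@H]3CC[C@@]3(C)O[C@H]3[C@H]2OC1=O | target

**Summary and risks**

Total step count: 23. Longest linear sequence: 21 steps (steps 1–12 and 15–23, from (S)-carvone).

Steps most likely to fail:

Step 20. The triene may be lost before it is reduced (thermal 6π reclosure, 1,7-hydrogen shift, further photoisomerisation at the photostationary state), and the glycidic ester may be degraded by the 254 nm light, so that the side chain is lost. Fallback: the ring is opened one stage earlier and the sensitive acyl group is attached only after the ten-membered ring exists. Setting out from alcohol 25, irradiation and cold diimide reduction as above should give, through the hydroxy tetraene (1(10)E,2Z,4E)-13-acetoxy-8α-hydroxygermacra-1(10),2,4,7(11)-tetraen-12,6α-olide F1, the hydroxy triene (1(10)E,4E)-13-acetoxy-8α-hydroxygermacra-1(10),4,7(11)-trien-12,6α-olide F2. F2 is then acylated with mixed anhydride 28 (made from 26 through 27 as in step 19) and DMAP, which returns to the route at 31.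

Step 23. Under base, deprotonation at C6 (γ to the lactone carbonyl) may expel the mesylate by elimination, or the free C4 hydroxyl may open the 1,10-epoxide across the ring, instead of the wanted closure. Fallback: setting out from diol 33, a Mitsunobu cyclodehydration (PPh3, diisopropyl azodicarboxylate, toluene, 0 → 20 °C) activates the less hindered secondary 5-hydroxyl as the oxyphosphonium ion under neutral conditions. The tertiary 4-hydroxyl displaces it with the same inversion at C5, so the route is rejoined directly at 35 and no compound outside the list is made (F0).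

Step 10. Deprotonation of 14 may not discriminate C8 from C6 (poor regioselectivity of enolisation), which would scramble the order in which the two oxygens are introduced. Fallback: regiocontrol is given up and the two hydroxyls are told apart afterwards by their steric environment. Setting out from 14, the Davis oxidation is run as before and the mixture of 15 and its regioisomer 6α-hydroxy-11,12,13-trinor-5α-eudesma-1,3-dien-7-one F3 is oxidised a second time (2.2 equiv KN(SiMe3)2, the alkoxide steering enolisation to the free side) to 6α,8α-dihydroxy-11,12,13-trinor-5α-eudesma-1,3-dien-7-one F4. One equivalent of t-BuMe2SiCl with imidazole should then silylate the less hindered 8-hydroxyl (O-6 is flanked by the ring fusion and the C4 methyl), which returns to the route at 17.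

Further compounds
F1 | step 20 | (1(10)E,2Z,4E)-13-acetoxy-8α-hydroxygermacra-1(10),2,4,7(11)-tetraen-12,6α-olide | CC(=O)OCC1=C2[C@@H](O)C/C(C)=C/C=C\C(C)=C\[C@H]2OC1=O
F2 | step 20 | (1(10)E,4E)-13-acetoxy-8α-hydroxygermacra-1(10),4,7(11)-trien-12,6α-olide | CC(=O)OCC1=C2[C@@H](O)C/C(C)=C/CC/C(C)=C/[C@H]2OC1=O
F0 | step 23 | none | none
F3 | step 10 | 6α-hydroxy-11,12,13-trinor-5α-eudesma-1,3-dien-7-one | CC=1[C@@H]2[C@@H](O)C(=O)CC[C@@]2(C)C=CC=1
F4 | step 10 | 6α,8α-dihydroxy-11,12,13-trinor-5α-eudesma-1,3-dien-7-one | CC=1[C@@H]2[C@@H](O)C(=O)[C@@H](O)C[C@@]2(C)C=CC=1
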